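The ratio of Q found to E lost in the first reading of birch, the earlier run, shows how E divides between its two ways out. That division is the first step in reckoning how much of the charge reaches the ring pool, Q with G, in oak, the flask asked about.

| setting | oak | birch | flask |
|---|---|---|---|
| E | 0.050 M | 0.034 M | 0.050 M |
| temperature | 60 °C | 66 °C | 60 °C |
| remark | the very flask that is asked about, followed so far | run made earlier |  |
| time |  |  | 15 h |

| run | time / min | Q / % | E / % |
|---|---|---|---|
| oak | 60.0 | 23.1 | 8.8 |
| oak | 180 | 15.0 | 1.4 |
| oak | 360 | 12.7 | 0 |
| oak | 600 | 14.3 | 0 |
| birch | 2.50 | 9.5 | 78.6 |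
| birch | 8.00 | 20.8 | 50.4 |
| birch | 12.0 | 24.6 | 38.4 |
| birch | 20.0 | 31.2 | 24.8 |

(each reading ± 0.5 percentage points)

- a species is counted by the E in it: one Z counts as two
- what is taken out of Q is counted as made
- the numbers in the tables scatter with a standard deviation of 0.5 percentage points
- steps thought possible: 2 E -> Z; E -> Q; Q <-> G
- additions bring no volume worth counting

- gamma: at 15 h raise the temperature by 20 K, then wait 8.0 h
- alpha: at 15 h add E, 50.0% of the amount charged, then wait 8.0 h
- theta: change nothing and wait 8.0 h more
- epsilon: at 15 h take out 90% of the Q then present, then wait 8.0 h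

1. Q, in percent of the E first charged, at 15 h
2. the remedy with the largest gain of Q, or "none" below 2 percentage points (gamma / alpha / theta / epsilon / none)
3. Q present, with what was taken out counted in, in percent of the E first charged, after gamma
4. Q present, with what was taken out counted in, in percent of the E first charged, after theta

At 2.50 min, birch holds Q 9.5% against E lost 21.4%, so the ring's share, its selectivity, reads 0.444, while the fraction of the charge still there averages 0.893. If E goes to Q at first order and to Z at second order, the share at fraction y is x/(x+y), where x is the crossing fraction: the fraction of the charge at which both paths use E equally fast. Birch gives 0.713.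

A crossing fraction scales inversely with the charge, so oak gets 0.485, which is less than the full charge, with the temperature difference between 66 °C and 60 °C left out. Summed over a run, the ring pool (Q with G) is x·ln((1+x)/x), which is 54.3% for oak.

My own reckoning follows. Oak's late Q readings, with E at 0%, average 13.5%, so Q is 0.249 of the pool. Alpha starts at crossing fraction 0.970 and gains 8.5 percentage points, and epsilon gains 9.1 points. G holds 41 points, more than either gain, but oak's readings at one temperature do not show which way heat moves it. The next run to make is therefore gamma.

The forecast gives Q 13.5% now, 13.5% after theta, 14% after gamma, and best alpha. Its ring pool is about 34%, below mine, and on gamma it says “The data barely fix its temperature dependence”.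

The flask gives Q 13.3% at the asked time and 13.3% after theta. The gains are 8.8 points for alpha, 8.5 points for epsilon and 16 points for gamma, which reaches 29.7%. The best remedy is gamma.

    2 E → Z (k = 0.0110 L mol⁻¹ s⁻¹, Ea = 52.0 kJ mol⁻¹)
    E → Q (k = 3.70 × 10⁻⁴ s⁻¹, Ea = 97.0 kJ mol⁻¹)
    Q ⇌ G (K = 2.50, k = 2.50 × 10⁻⁴ s⁻¹, Ea = 95.0 kJ mol⁻¹, ΔH = −73.0 kJ mol⁻¹)
    (constants at 60 °C)

The forecast and the flask part on gamma. At the start of oak, E goes to Q at 0.34 of its rate to Z, and by 900 min Z stands at 53.6% beside G 33.1% and Q 13.3%, a pool of 46.4% against my 54.3%. On the neighbour charged with 0.013 M, the crossing fraction becomes 1.86, above the full charge, and the pool 80.0%. The computed neighbour holds Q 21.2% and G 52.9%, together 74.1%.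

The runs stem from a simulated flask from invented constants; noise was put on by code.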